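**Retrosynthetic overview**
- Feature: C8 is a CH that carries the aryl ether oxygen (bound to C4' of the allyl-dimethoxyphenyl ring) and the bond to the benzylic carbinol C7. This is the imprint of a carbene carbon that has entered a phenol O–H bond and then been caught by an aldehyde carbonyl.
- C9 methyl ⇐ CH2OTs ⇐ CH2OH ⇐ CO2Et, so C9 arrives as the ester carbon of a diazoacetate.
- Key disconnection: C8–O and C7–C8 are cut together, giving the allyl-dimethoxyphenol, ethyl diazoacetate and 3,4,5-trimethoxybenzaldehyde; C7 and C8 are configured in that one step by a chiral phosphoric acid.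
- Rings: both benzene rings are bought; no ring is formed at any stage.

Key step: step 1

Remark on the chemistry: the sense of induction of a chiral phosphoric acid in this unprecedented coupling cannot be fixed on paper. The (R)-acid is written, and its enantiomer is to be used if the first experiment shows the (R)-acid to favour the mirror-image ester. C7, C8 and C9 are the neolignan locants (carbinol, ether carbon, methyl).

**Step 1**
Reactants: 1 4-allyl-2,6-dimethoxyphenol; 2 ethyl diazoacetate; 3 3,4,5-trimethoxybenzaldehyde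
Product: 6 ethyl (2S,3S)-2-(4-allyl-2,6-dimethoxyphenoxy)-3-hydroxy-3-(3,4,5-trimethoxyphenyl)propanoate, via oxonium ylide 4 (not isolated), via ketene hemiacetal enol 5 (not isolated)
Conditions: Rh2(OAc)4 (1 mol%), (R)-3,3'-bis(2,4,6-triisopropylphenyl)-1,1'-binaphthyl-2,2'-diyl hydrogen phosphate (10 mol%), 3 (2 equiv), 4 Å MS, CH2Cl2, 0 °C; 2 (1.5 equiv) in CH2Cl2 added over 6 h by syringe pump
Reagents that add atoms: none
Why: Proposed new method: Rh2(OAc)4 expels N2 from 2 to give an electrophilic divalent-rhodium carbenoid that is captured by the phenol oxygen of 1 as oxonium ylide 4, which passes its proton to the ester carbonyl to give enol 5, and the nucleophilic carbon of 5 adds to aldehyde 3 held on the phosphoric acid before tautomerisation to the simple O–H insertion product can occur, so that the C8–O and C7–C8 bonds of the target are formed in one operation. The closest known reaction type is the Rh2(OAc)4/chiral phosphoric acid co-catalysed three-component aldol-type and Mannich-type trapping of oxonium ylides made from aryl diazoacetates and alcohols or water, whereas here an acceptor-only diazoacetate, a phenol as the O–H donor and an aromatic aldehyde are combined. No ring is closed. Both new stereocentres (C2 and C3 of the ester) are set in the C–C bond-forming transition state, in which the acid is expected to hold the enol O–H on its P=O oxygen and the aldehyde on its P–OH while the 2,4,6-triisopropylphenyl groups must enforce union of the Si face of the enol carbon with the Re face of the aldehyde, the pairing that corresponds to the erythro (2S,3S) ester. The step needs capture of the carbenoid by the phenol O–H in preference to cyclopropanation of the allyl group, carbonyl ylide formation and carbene dimerisation, which the nucleophilic phenol oxygen and the slow addition of 2 should secure, and it needs trapping to be faster than the proton shift, for which the excess of non-enolisable 3, the dry medium and the low temperature are chosen. The two meta methoxy groups of 3 withdraw inductively and the flanked para methoxy group is twisted out of conjugation, so the carbonyl group should be about as electrophilic as that of benzaldehyde.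

**Step 2**
Reactants: 6 ethyl (2S,3S)-2-(4-allyl-2,6-dimethoxyphenoxy)-3-hydroxy-3-(3,4,5-trimethoxyphenyl)propanoate
Product: 7 (1S,2R)-2-(4-allyl-2,6-dimethoxyphenoxy)-1-(3,4,5-trimethoxyphenyl)propane-1,3-diol
Conditions: LiAlH4 (1.5 equiv), THF, 0 °C; then H2O, 15% aq. NaOH
Reagents that add atoms: none
Why: Hydride reduction of an ester to the primary alcohol with LiAlH4 is fast at 0 °C for an α-aryloxy ester and should outrun retro-aldol cleavage of the aluminium alkoxide, so both stereocentres are carried through (the ether carbon changes from S to R only because the CIP ranking changes), while the isolated allyl double bond and the aryl methyl ethers are inert.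

**Step 3**
Reactants: 7 (1S,2R)-2-(4-allyl-2,6-dimethoxyphenoxy)-1-(3,4,5-trimethoxyphenyl)propane-1,3-diol
Product: 8 (2R,3S)-2-(4-allyl-2,6-dimethoxyphenoxy)-3-hydroxy-3-(3,4,5-trimethoxyphenyl)propyl 4-methylbenzenesulfonate
Conditions: TsCl (1.1 equiv), pyridine, CH2Cl2, −10 → 0 °C
Reagents that add atoms: p-toluenesulfonyl chloride (TsCl), Cc1ccc(S(=O)(=O)Cl)cc1
Why: Selective sulfonylation (tosylation) of a primary alcohol in a 1,3-diol: the unhindered CH2OH should react much faster than the secondary benzylic hydroxyl, which is flanked by the trimethoxyphenyl ring and the aryloxy-bearing carbon, and no stereocentre is touched.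

**Step 4**
Reactants: 8 (2R,3S)-2-(4-allyl-2,6-dimethoxyphenoxy)-3-hydroxy-3-(3,4,5-trimethoxyphenyl)propyl 4-methylbenzenesulfonate
Product: 9 (1S,2R)-2-(4-allyl-2,6-dimethoxyphenoxy)-1-(3,4,5-trimethoxyphenyl)propan-1-ol
Conditions: LiEt3BH (3 equiv), THF, 0 °C → rt; then H2O
Reagents that add atoms: none
Why: SN2 hydride displacement of a primary tosylate by LiEt3BH (reduction of a sulfonate to the hydrocarbon): the first equivalent deprotonates the carbinol and further hydride attacks the CH2 carbon, which is not stereogenic, so C7 (S) and C8 (R) keep their configuration and the alkene and aryl ethers are untouched.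

**Compound list**
1 | 4-allyl-2,6-dimethoxyphenol | C=CCc1cc(OC)c(O)c(OC)c1 | starting material
2 | ethyl diazoacetate | CCOC(=O)C=[N+]=[N-] | starting material
3 | 3,4,5-trimethoxybenzaldehyde | COc1cc(C=O)cc(OC)c1OC | starting material
4 | oxonium ylide: (4-allyl-2,6-dimethoxyphenyl)oxonium bearing the carbanionic CH–CO2Et carbon on oxygen (metal-free form) | C=CCc1cc(OC)c([OH+][CH-]C(=O)OCC)c(OC)c1 | intermediate
5 | ketene hemiacetal enol: (E)-2-(4-allyl-2,6-dimethoxyphenoxy)-1-ethoxyethen-1-ol, O–H cis to the aryloxy group | C=CCc1cc(OC)c(O/C=C(\O)OCC)c(OC)c1 | intermediate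
6 | ethyl (2S,3S)-2-(4-allyl-2,6-dimethoxyphenoxy)-3-hydroxy-3-(3,4,5-trimethoxyphenyl)propanoate (erythro) | C=CCc1cc(OC)c(O[C@H](C(=O)OCC)[C@@H](O)c2cc(OC)c(OC)c(OC)c2)c(OC)c1 | intermediate
7 | (1S,2R)-2-(4-allyl-2,6-dimethoxyphenoxy)-1-(3,4,5-trimethoxyphenyl)propane-1,3-diol | C=CCc1cc(OC)c(O[C@H](CO)[C@@H](O)c2cc(OC)c(OC)c(OC)c2)c(OC)c1 | intermediate
8 | (2R,3S)-2-(4-allyl-2,6-dimethoxyphenoxy)-3-hydroxy-3-(3,4,5-trimethoxyphenyl)propyl 4-methylbenzenesulfonate | C=CCc1cc(OC)c(O[C@H](COS(=O)(=O)c3ccc(C)cc3)[C@@H](O)c2cc(OC)c(OC)c(OC)c2)c(OC)c1 | intermediate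
9 | (1S,2R)-2-(4-allyl-2,6-dimethoxyphenoxy)-1-(3,4,5-trimethoxyphenyl)propan-1-ol, erythro (7S,8R) | C=CCc1cc(OC)c(O[C@H](C)[C@@H](O)c2cc(OC)c(OC)c(OC)c2)c(OC)c1 | target

**Step count**
Total steps: 4. Longest linear sequence: 4 steps (1 + 2 + 3 → 6 → 7 → 8 → 9).

**Steps most likely to fail**

Step 1 (proposed new method). The proton shift of the ylide or enol may outrun the aldol trapping, so that only the O–H insertion product forms. Carbene transfer may also go to the allyl double bond or to the hydroxyl of the product, and the acid may give poor facial control. The fallback uses known chemistry, sets out from 1 and comes back to the route at 9, so steps 2 to 4 are then not needed. Mitsunobu etherification of 1 with ethyl (S)-lactate (PPh3, DIAD, THF), with inversion, should give ethyl (R)-2-(4-allyl-2,6-dimethoxyphenoxy)propanoate F1. MeNH(OMe)·HCl and iPrMgCl in THF at −20 °C should convert it into (R)-2-(4-allyl-2,6-dimethoxyphenoxy)-N-methoxy-N-methylpropanamide F2. Commercial 3,4,5-trimethoxyphenylmagnesium bromide in THF should then give (R)-2-(4-allyl-2,6-dimethoxyphenoxy)-1-(3,4,5-trimethoxyphenyl)propan-1-one F3. Reduction of this ketone with Zn(BH4)2 in Et2O at −30 °C under chelation control (Cram cyclic model, hydride entering from the side of the C8 hydrogen) should give the erythro (7S,8R) alcohol 9. The ketone is to be handled cold and without base, because its α-hydrogen is acidic.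

Step 3. Both hydroxyls may be sulfonylated, or the monotosylate may close to an oxetane under the basic conditions. The fallback removes the need for selectivity by protecting first; it sets out from 6 and comes back at 9. Silylation of the carbinol with tBuMe2SiOTf and 2,6-lutidine in CH2Cl2 at −78 °C should give ethyl (2S,3S)-2-(4-allyl-2,6-dimethoxyphenoxy)-3-[(tert-butyldimethylsilyl)oxy]-3-(3,4,5-trimethoxyphenyl)propanoate F4. iBu2AlH in CH2Cl2 should reduce the ester to (2R,3S)-2-(4-allyl-2,6-dimethoxyphenoxy)-3-[(tert-butyldimethylsilyl)oxy]-3-(3,4,5-trimethoxyphenyl)propan-1-ol F5. TsCl, Et3N and DMAP should give (2R,3S)-2-(4-allyl-2,6-dimethoxyphenoxy)-3-[(tert-butyldimethylsilyl)oxy]-3-(3,4,5-trimethoxyphenyl)propyl 4-methylbenzenesulfonate F6. LiEt3BH in THF should give tert-butyl[(1S,2R)-2-(4-allyl-2,6-dimethoxyphenoxy)-1-(3,4,5-trimethoxyphenyl)propoxy]dimethylsilane F7, and Bu4NF in THF should release 9.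

Step 4. Hydride may attack sulfur, cleaving S–O and returning the diol. The lithium alkoxide may also displace the tosylate to close an oxetane, or elimination may give an enol ether. The fallback replaces the basic polar displacement by a neutral radical chain reduction; it sets out from 8 and comes back at 9. Finkelstein exchange with NaI in acetone at reflux should give (1S,2S)-2-(4-allyl-2,6-dimethoxyphenoxy)-3-iodo-1-(3,4,5-trimethoxyphenyl)propan-1-ol F8. Bu3SnH with AIBN in benzene at 80 °C, run at high stannane concentration so that hydrogen transfer outruns loss of the β-aryloxy group, should reduce it to 9. The closest analogy is the stannane reduction of 2-iodo aryl glycosides, where a β-aryloxy alkyl radical is reduced without fragmentation.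

**Further compounds**
F1 | step 1 | ethyl (R)-2-(4-allyl-2,6-dimethoxyphenoxy)propanoate | C=CCc1cc(OC)c(O[C@H](C)C(=O)OCC)c(OC)c1
F2 | step 1 | (R)-2-(4-allyl-2,6-dimethoxyphenoxy)-N-methoxy-N-methylpropanamide | C=CCc1cc(OC)c(O[C@H](C)C(=O)N(C)OC)c(OC)c1
F3 | step 1 | (R)-2-(4-allyl-2,6-dimethoxyphenoxy)-1-(3,4,5-trimethoxyphenyl)propan-1-one | C=CCc1cc(OC)c(O[C@H](C)C(=O)c2cc(OC)c(OC)c(OC)c2)c(OC)c1
F4 | step 3 | ethyl (2S,3S)-2-(4-allyl-2,6-dimethoxyphenoxy)-3-[(tert-butyldimethylsilyl)oxy]-3-(3,4,5-trimethoxyphenyl)propanoate | C=CCc1cc(OC)c(O[C@H](C(=O)OCC)[C@@H](O[Si](C)(C)C(C)(C)C)c2cc(OC)c(OC)c(OC)c2)c(OC)c1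
F5 | step 3 | (2R,3S)-2-(4-allyl-2,6-dimethoxyphenoxy)-3-[(tert-butyldimethylsilyl)oxy]-3-(3,4,5-trimethoxyphenyl)propan-1-ol | C=CCc1cc(OC)c(O[C@H](CO)[C@@H](O[Si](C)(C)C(C)(C)C)c2cc(OC)c(OC)c(OC)c2)c(OC)c1
F6 | step 3 | (2R,3S)-2-(4-allyl-2,6-dimethoxyphenoxy)-3-[(tert-butyldimethylsilyl)oxy]-3-(3,4,5-trimethoxyphenyl)propyl 4-methylbenzenesulfonate | C=CCc1cc(OC)c(O[C@H](COS(=O)(=O)c3ccc(C)cc3)[C@@H](O[Si](C)(C)C(C)(C)C)c2cc(OC)c(OC)c(OC)c2)c(OC)c1
F7 | step 3 | tert-butyl[(1S,2R)-2-(4-allyl-2,6-dimethoxyphenoxy)-1-(3,4,5-trimethoxyphenyl)propoxy]dimethylsilane | C=CCc1cc(OC)c(O[C@H](C)[C@@H](O[Si](C)(C)C(C)(C)C)c2cc(OC)c(OC)c(OC)c2)c(OC)c1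
F8 | step 4 | (1S,2S)-2-(4-allyl-2,6-dimethoxyphenoxy)-3-iodo-1-(3,4,5-trimethoxyphenyl)propan-1-ol | C=CCc1cc(OC)c(O[C@H](CI)[C@@H](O)c2cc(OC)c(OC)c(OC)c2)c(OC)c1
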